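**Retrosynthetic overview**
1. Target 16 comes from 3-chloroflavone 14 by two end-game cleavages: hydrogenolysis of the C3–Cl and 3'-O-benzyl bonds, then chelation-controlled 5-O-demethylation.
2. The strategy rests on C3 of ring C: a lone CH between C2 (which carries ring B and O1) and the C4 carbonyl. Ring C is therefore the furan ring of a 2-aryl-3-oxybenzofuran plus one carbon, and 14 is disconnected to silyl enol ether 10 and the carbene carbon of chloroform 11 (new bonds C2–C3 and C3–C4).
3. Compound 10 comes from O-silylation of 2-arylbenzofuranone 9, which comes from palladium-catalysed α-arylation of commercial 4,6-dimethoxybenzofuran-3(2H)-one 8 with aryl bromide 7.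
4. Bromide 7 comes from syringol 1: benzylation, symmetric dibromination, exchange of one bromide for OH (lithiation, borylation, oxidation) and O-methylation. Symmetry fixes the regiochemistry, which halogenation of an unsymmetrical tetraoxygenated benzene would not do reliably.
5. Ring order: rings A and B and the furan ring are bought in; the aryl–C2 bond is made in step 5; ring C is the only ring formed, by expansion of the furan in step 7.

Key step: step 7

Assumption: 1, 8 and 11 are taken as commercial; 9 and 12 are racemic, their stereocentres vanish in steps 6 and 7, and the achiral target needs no stereocontrol.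

**Step 1**
Reactants: 1 2,6-dimethoxyphenol (syringol)
Product: 2 2-(benzyloxy)-1,3-dimethoxybenzene
Conditions: BnBr, K2CO3, DMF, 60 °C
Reagents that add atoms: benzyl bromide, BrCc1ccccc1
Why: Williamson ether synthesis on the phenoxide; the benzyl group marks the future 3'-oxygen and removes the para-directing power of the free phenol.

**Step 2**
Reactants: 2 2-(benzyloxy)-1,3-dimethoxybenzene
Product: 3 3-(benzyloxy)-1,5-dibromo-2,4-dimethoxybenzene
Conditions: NBS (2.2 equiv), MeCN, 0 °C → 40 °C, dark
Reagents that add atoms: N-bromosuccinimide, O=C1CCC(=O)N1Br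
Why: Electrophilic aromatic bromination; each outer methoxy group is coplanar and directs ortho to itself and para to the other, while the twisted central benzyloxy group does not activate C5, so the symmetric 4,6-dibromide of 2 should form.

**Step 3**
Reactants: 3 3-(benzyloxy)-1,5-dibromo-2,4-dimethoxybenzene
Product: 6 3-(benzyloxy)-5-bromo-2,4-dimethoxyphenol, via aryllithium 4 (not isolated), via dimethyl arylboronate 5 (not isolated)
Conditions: n-BuLi (1.0 equiv), THF, −78 °C; B(OMe)3, −78 °C → 0 °C; AcOH, 30% aq. H2O2, 0 °C → rt
Reagents that add atoms: hydrogen peroxide, OO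
Why: Bromine–lithium exchange with one equivalent of n-BuLi replaces one of the two equivalent bromides, so no regiochemical choice arises; borylation and peroxide oxidation of the arylboronate (1,2-aryl shift from boron to oxygen) should give the phenol.

**Step 4**
Reactants: 6 3-(benzyloxy)-5-bromo-2,4-dimethoxyphenol
Product: 7 3-(benzyloxy)-1-bromo-2,4,5-trimethoxybenzene
Conditions: MeI, K2CO3, DMF, rt
Reagents that add atoms: iodomethane, CI
Why: Williamson O-methylation of the phenoxide completes the ring B pattern, with bromine at the future C1'.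

**Step 5**
Reactants: 7 3-(benzyloxy)-1-bromo-2,4,5-trimethoxybenzene; 8 4,6-dimethoxybenzofuran-3(2H)-one
Product: 9 2-[3-(benzyloxy)-2,4,5-trimethoxyphenyl]-4,6-dimethoxybenzofuran-3(2H)-one (racemic)
Conditions: Pd2(dba)3 (2 mol%), XPhos (5 mol%), NaOtBu (2.2 equiv), toluene, 80 °C, argon; then degassed 1 M HCl
Reagents that add atoms: none
Why: Buchwald–Hartwig-type palladium-catalysed ketone α-arylation; the sodium enolate of 8 is nucleophilic at C2 and should couple with the arylpalladium bromide, the more acidic product rests as its enolate whose ortho-substituted aryl group blocks a second arylation, and the new C2 stereocentre is racemic and is removed in step 6.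

**Step 6**
Reactants: 9 2-[3-(benzyloxy)-2,4,5-trimethoxyphenyl]-4,6-dimethoxybenzofuran-3(2H)-one
Product: 10 2-[3-(benzyloxy)-2,4,5-trimethoxyphenyl]-3-(tert-butyldimethylsilyloxy)-4,6-dimethoxybenzofuran
Conditions: TBSOTf, Et3N, CH2Cl2, 0 °C, argon
Reagents that add atoms: tert-butyldimethylsilyl trifluoromethanesulfonate, CC(C)(C)[Si](C)(C)OS(=O)(=O)C(F)(F)F
Why: O-silylation of an enolisable ketone with a silyl triflate and amine base (silyl enol ether formation); silylation on oxygen makes the furan ring aromatic, so a single enol ether is expected and the C2 stereocentre disappears.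

**Step 7**
Reactants: 10 2-[3-(benzyloxy)-2,4,5-trimethoxyphenyl]-3-(tert-butyldimethylsilyloxy)-4,6-dimethoxybenzofuran; 11 chloroform
Product: 14 3'-benzyloxy-3-chloro-5,7,2',4',5'-pentamethoxyflavone, via dichlorocyclopropane adduct 12 (not isolated), via silyloxyflavylium chloride 13 (not isolated)
Conditions: KOtBu (3 equiv), CHCl3 (4 equiv, slow addition), THF–hexane, −40 °C → rt; then 1 M HCl
Reagents that add atoms: none
Why: Proposed new method: KOtBu turns chloroform 11 into the trichloromethyl anion, which loses chloride to give dichlorocarbene; this electrophile should add in a concerted (2+1) cheletropic step to the C2=C3 bond of 10, the only C=C bond that carries two oxygen donors and lies outside a benzene ring, to give the cis-fused dichlorocyclopropane 12. In 12 the chloride syn to the five-membered ring should ionise while the shared C2–C3 bond opens in a disrotatory two-electron electrocyclic step, pushed by the lone pairs of O1 and of the silyloxy oxygen, to the aromatic 3-chloro-4-silyloxyflavylium chloride 13, and chloride (or tert-butoxide) then takes the silyl group from oxygen to leave the C4 carbonyl of 14. The carbene carbon becomes C3 and makes the C2–C3 and C3–C4 bonds; ring C is thus not closed by a cyclisation but arises by one-carbon expansion of the furan ring, and the two stereocentres of 12 are erased on opening, so none has to be controlled. The closest known reaction types are the dihalocarbene ring enlargement of cyclic silyl enol ethers to 2-halo-enones and the Ciamician–Dennstedt expansion of indoles to 3-chloroquinolines; a 3-silyloxybenzofuran has not been taken to a flavone in this way. The step needs chemoselectivity for the furan double bond over the two alkoxyarene rings, which rests on the double oxygen donation into C2=C3 and on the inertness of neutral aryl ethers to dichlorocarbene, and it needs the O–Si bond to outlast the alkoxide until the carbene has added, which the hindered silyl group and the low temperature should secure. Which carbon ends as C4 is fixed by the position of the silyloxy group, so no regiochemical choice is left to the reaction.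

**Step 8**
Reactants: 14 3'-benzyloxy-3-chloro-5,7,2',4',5'-pentamethoxyflavone
Product: 15 3'-hydroxy-5,7,2',4',5'-pentamethoxyflavone
Conditions: H2 (1 atm), 10% Pd/C, NaOAc, EtOAc–MeOH, rt
Reagents that add atoms: none
Why: Heterogeneous catalytic hydrogenolysis; palladium on carbon should cleave the benzylic C–O bond and, with acetate taking up HCl, the activated vinylic C3–Cl bond, while the C2=C3 bond of the vinylogous ester is reduced much more slowly, so the reaction is stopped after two equivalents of hydrogen.

**Step 9**
Reactants: 15 3'-hydroxy-5,7,2',4',5'-pentamethoxyflavone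
Product: 16 5,3'-dihydroxy-7,2',4',5'-tetramethoxyflavone
Conditions: BCl3 (3 equiv), CH2Cl2, −78 °C → 0 °C; then H2O
Reagents that add atoms: none
Why: Chelation-controlled Lewis acid ether cleavage; BCl3 bridges the C4 carbonyl and the peri 5-methoxy oxygen in a six-membered chelate and chloride removes only that methyl group, the 3'-hydroxyl being held as a borate until hydrolysis and the other aryl methyl ethers being inert at this temperature.

**Compound list**
1 | 2,6-dimethoxyphenol (syringol) | COc1cccc(OC)c1O | starting material
2 | 2-(benzyloxy)-1,3-dimethoxybenzene | COc1cccc(OC)c1OCc1ccccc1 | intermediate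
3 | 3-(benzyloxy)-1,5-dibromo-2,4-dimethoxybenzene | COc1c(Br)cc(Br)c(OC)c1OCc1ccccc1 | intermediate
4 | [3-(benzyloxy)-5-bromo-2,4-dimethoxyphenyl]lithium (not isolated) | COc1c([Li])cc(Br)c(OC)c1OCc1ccccc1 | intermediate
5 | dimethyl [3-(benzyloxy)-5-bromo-2,4-dimethoxyphenyl]boronate (not isolated) | COB(OC)c1cc(Br)c(OC)c(OCc2ccccc2)c1OC | intermediate
6 | 3-(benzyloxy)-5-bromo-2,4-dimethoxyphenol | COc1c(O)cc(Br)c(OC)c1OCc1ccccc1 | intermediate
7 | 3-(benzyloxy)-1-bromo-2,4,5-trimethoxybenzene | COc1cc(Br)c(OC)c(OCc2ccccc2)c1OC | intermediate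
8 | 4,6-dimethoxybenzofuran-3(2H)-one | COc1cc(OC)c2c(c1)OCC2=O | starting material
9 | 2-[3-(benzyloxy)-2,4,5-trimethoxyphenyl]-4,6-dimethoxybenzofuran-3(2H)-one (racemic at C2) | COc1cc(OC)c2c(c1)OC(c1cc(OC)c(OC)c(OCc3ccccc3)c1OC)C2=O | intermediate
10 | 2-[3-(benzyloxy)-2,4,5-trimethoxyphenyl]-3-(tert-butyldimethylsilyloxy)-4,6-dimethoxybenzofuran | COc1cc(OC)c2c(O[Si](C)(C)C(C)(C)C)c(-c3cc(OC)c(OC)c(OCc4ccccc4)c3OC)oc2c1 | intermediate
11 | chloroform | ClC(Cl)Cl | starting material
12 | 1a-[3-(benzyloxy)-2,4,5-trimethoxyphenyl]-6b-(tert-butyldimethylsilyloxy)-1,1-dichloro-4,6-dimethoxy-1a,6b-dihydro-1H-cyclopropa[b]benzofuran (racemic; the cis ring fusion is the only possible one; not isolated) | COc1cc(OC)c2c(c1)OC1(c3cc(OC)c(OC)c(OCc4ccccc4)c3OC)C(Cl)(Cl)C21O[Si](C)(C)C(C)(C)C | intermediate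
13 | 2-[3-(benzyloxy)-2,4,5-trimethoxyphenyl]-4-(tert-butyldimethylsilyloxy)-3-chloro-5,7-dimethoxychromenylium chloride (not isolated) | COc1cc(OC)c2c(O[Si](C)(C)C(C)(C)C)c(Cl)c(-c3cc(OC)c(OC)c(OCc4ccccc4)c3OC)[o+]c2c1.[Cl-] | intermediate
14 | 3'-benzyloxy-3-chloro-5,7,2',4',5'-pentamethoxyflavone | COc1cc(OC)c2c(=O)c(Cl)c(-c3cc(OC)c(OC)c(OCc4ccccc4)c3OC)oc2c1 | intermediate
15 | 3'-hydroxy-5,7,2',4',5'-pentamethoxyflavone | COc1cc(OC)c2c(=O)cc(-c3cc(OC)c(OC)c(O)c3OC)oc2c1 | intermediate
16 | 5,3'-dihydroxy-7,2',4',5'-tetramethoxyflavone | COc1cc(O)c2c(=O)cc(-c3cc(OC)c(OC)c(O)c3OC)oc2c1 | target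

**Step count**
Total steps: 9. Longest linear sequence: 9 steps (1 → 16; compounds 8 and 11 enter as commercial materials).

**Steps most likely to fail**

1. Step 7 (proposed new method). The alkoxide may remove the silyl group before the carbene adds, so that the free enolate is dichloromethylated at C2 without ring enlargement. The carbene may also add too slowly to the crowded tetrasubstituted double bond and be consumed by tert-butoxide. The fallback uses known chemistry, sets out from 7 and comes back at 15. Bromine–lithium exchange on 7 (n-BuLi, THF, −78 °C) and formylation with DMF should give 3-(benzyloxy)-2,4,5-trimethoxybenzaldehyde F1. Claisen–Schmidt condensation with commercial 2'-hydroxy-4',6'-dimethoxyacetophenone (KOH, EtOH, rt) should give (E)-3-[3-(benzyloxy)-2,4,5-trimethoxyphenyl]-1-(2-hydroxy-4,6-dimethoxyphenyl)prop-2-en-1-one F2. Oxidative cyclisation of this 2'-hydroxychalcone (catalytic I2, DMSO, 120 °C) should give 3'-benzyloxy-5,7,2',4',5'-pentamethoxyflavone F3. Hydrogenolysis of the benzyl ether (H2, Pd/C, EtOAc–MeOH) then gives 15, and step 9 follows.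

2. Step 5. Coupling of the electron-rich, ortho-substituted bromide with the stabilised aromatic enolate may be slow, so that the catalyst decays or the bromide is only reduced. A second arylation at C2, or oxidation of the product enolate at C2 by traces of air, is also possible. The fallback sets out from 7 and comes back at 9, and builds the furanone ring instead of arylating it. The aryllithium from 7 (n-BuLi, THF, −78 °C) is added to ethyl glyoxylate to give ethyl 2-[3-(benzyloxy)-2,4,5-trimethoxyphenyl]-2-hydroxyacetate F4. Mitsunobu etherification with 3,5-dimethoxyphenol (PPh3, DIAD, THF) should give ethyl 2-[3-(benzyloxy)-2,4,5-trimethoxyphenyl]-2-(3,5-dimethoxyphenoxy)acetate F5. Saponification (LiOH, THF–H2O) gives 2-[3-(benzyloxy)-2,4,5-trimethoxyphenyl]-2-(3,5-dimethoxyphenoxy)acetic acid F6. Intramolecular Friedel–Crafts acylation (TFAA, CH2Cl2, 0 °C) at either of the two equivalent positions ortho to the ether oxygen closes the furanone ring and gives 9.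

3. Step 8. The C2=C3 bond may be saturated to the flavanone once the chloride is gone, or the vinylic C–Cl bond may be cleaved incompletely while the benzyl ether is already lost. The fallback sets out from 14 and comes back at 16; it separates the two cleavages and uses no hydrogen gas. BCl3 (CH2Cl2, −78 °C → 0 °C) removes the benzyl group and the chelated 5-methyl group in one operation to give 3-chloro-5,3'-dihydroxy-7,2',4',5'-tetramethoxyflavone F7. Homogeneous palladium-catalysed transfer hydrodechlorination with formate (Pd(OAc)2, XPhos, HCO2Na, DMF, 80 °C) then gives 16 directly.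

**Further compounds**
F1 | step 7 | 3-(benzyloxy)-2,4,5-trimethoxybenzaldehyde | COc1cc(C=O)c(OC)c(OCc2ccccc2)c1OC
F2 | step 7 | (E)-3-[3-(benzyloxy)-2,4,5-trimethoxyphenyl]-1-(2-hydroxy-4,6-dimethoxyphenyl)prop-2-en-1-one | COc1cc(O)c(C(=O)/C=C/c2cc(OC)c(OC)c(OCc3ccccc3)c2OC)c(OC)c1
F3 | step 7 | 3'-benzyloxy-5,7,2',4',5'-pentamethoxyflavone | COc1cc(OC)c2c(=O)cc(-c3cc(OC)c(OC)c(OCc4ccccc4)c3OC)oc2c1
F4 | step 5 | ethyl 2-[3-(benzyloxy)-2,4,5-trimethoxyphenyl]-2-hydroxyacetate (racemic) | CCOC(=O)C(O)c1cc(OC)c(OC)c(OCc2ccccc2)c1OC
F5 | step 5 | ethyl 2-[3-(benzyloxy)-2,4,5-trimethoxyphenyl]-2-(3,5-dimethoxyphenoxy)acetate (racemic) | CCOC(=O)C(Oc1cc(OC)cc(OC)c1)c1cc(OC)c(OC)c(OCc2ccccc2)c1OC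
F6 | step 5 | 2-[3-(benzyloxy)-2,4,5-trimethoxyphenyl]-2-(3,5-dimethoxyphenoxy)acetic acid (racemic) | OC(=O)C(Oc1cc(OC)cc(OC)c1)c1cc(OC)c(OC)c(OCc2ccccc2)c1OC
F7 | step 8 | 3-chloro-5,3'-dihydroxy-7,2',4',5'-tetramethoxyflavone | COc1cc(O)c2c(=O)c(Cl)c(-c3cc(OC)c(OC)c(O)c3OC)oc2c1
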